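In the closed, stirred vessel L passes, on the proposed steps, into X, and D can take X up as E, so E rises and then falls again. The question is how high it gets and how soon it goes.

| setting | gamma | delta | zeta | flask |
|---|---|---|---|---|
| L | 0.50 M | 0.50 M | 0.50 M | 0.50 M |
| D | 1 equiv | 1 equiv | 2 equiv | 1.00 equiv |
| Z | 1.4 equiv | 2.2 equiv | 1 equiv | 1.00 equiv |
| remark | run made earlier | run made earlier | run made earlier |  |
| time |  |  |  | 4.0 d |

| run | time / d | E / % |
|---|---|---|
| gamma | 0.0833 | 1 |
| gamma | 0.167 | 7 |
| gamma | 0.333 | 11 |
| gamma | 0.833 | 3 |
| gamma | 1.67 | 0 |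
| gamma | 4.00 | 0 |
| delta | 0.0833 | 4 |
| delta | 0.167 | 9 |
| delta | 0.333 | 13 |
| delta | 0.833 | 3 |
| delta | 1.67 | 2 |
| delta | 4.00 | 0 |
| zeta | 0.0833 | 3 |
| zeta | 0.208 | 13 |
| zeta | 0.500 | 17 |
| zeta | 1.67 | 2 |
| zeta | 4.00 | 4 |

(scatter of a reading: 1.5 percentage points)

1. the moment within 4.0 d at which there is most E
2. the amount of E, in percent of the L charged, at that time
3. the first time at which E reaches 8.2%, in the same percent, in d

- the numbers in the tables scatter by 1.5 percentage points (one standard deviation)
- steps that have been proposed: L -> X; D + X <-> E; Z + X -> J; X -> G; 2 Z -> Q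

A rate constant gives the fraction of something that goes in each moment, so a first-order fall loses equal fractions in equal times and is a straight line in logarithms. I therefore count in powers of ten. In gamma, E falls from 11% at 0.333 d to 3% at 0.833 d, which is 0.564 of a power of ten, so a whole power takes 0.886 d. Delta gives 0.785 d. Both have the D of this flask, whereas zeta has twice as much, so I leave zeta aside. Their mean, 0.836 d, is my decade time: the time E takes to fall to a tenth once past its peak. It is rough, because the lower readings are not far above a scatter of 1.5 percentage points.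

For this flask I commit to about 12.0% near 0.333 d, and to the asked level just past 0.167 d, where the two runs average 8.00%. Two decades after the peak, at 2.00 d, I expect 0.120%. The forecast says 12.5% at 0.37 d, with the level reached at 0.18 d, and expects “a similar curve, perhaps lasting slightly longer”.

The flask peaks at 11.7% at 0.289 d and first reaches the level at 0.172 d, and at 2.00 d it holds 0.138% of E against my 0.120%.

    L → X (k = 0.122 h⁻¹)
    D + X ⇌ E (K = 22.6 L mol⁻¹, k = 79.9 L mol⁻¹ h⁻¹)
    Z + X → J (k = 1660 L mol⁻¹ h⁻¹)
    X → G (k = 4.50 h⁻¹)
    2 Z → Q (k = 3.11 L mol⁻¹ h⁻¹)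

At 0.237 d the flask's X has a half-life by passing into G of 0.15 h, far shorter than the 0.24 d of L by passing into X, the rate-limiting step, and X is made 1.01 times as fast as it is used up. That half-life of L comes to a decade of 0.786 d against my 0.836 d, and on this decade the neighbour flask read at 6.0 d stands 7.27 powers of ten below its peak of 11.7%, and it reads 0%.

All runs are simulated for substances that don't exist; scatter was added.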